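**Assumption:** atoms of all intermediates carry the chromone numbering of the target (O1, C2–C4, C4a, C5–C8, C8a). The SMILES is read as (5S,6S,7S,8R): 5-, 6- and 7-OH mutually cis, 8-Cl trans to 7-OH. Isovanillin, kojic acid, 2,2-dimethyl-1,3-dioxan-5-one and (R)-proline are taken as commercial.

## Retrosynthetic overview

1. The target is traced back to a C6 ketone whose O5 and O7 are tied in an acetonide; the last operations are acetal hydrolysis, C8–OH → C8–Cl with inversion, and C6=O → C6–OH.
2. Key disconnection: C7–C8 (amine-catalysed aldol) and C4a–C5 (palladium-catalysed ketone α-alkenylation) are cut together. This is a [3+3] annulation of 2,2-dimethyl-1,3-dioxan-5-one (C5–C6–C7) with a 2-formyl-4-oxopyran-3-yl triflate (C4a–C8a–C8).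
3. Enabling feature: C5–C6–C7 is a cis-1,2,3-triol, a reduced dihydroxyacetone. With C6 as ketone, C5 and C7 are both nucleophilic α-carbons, and the cis O5/O7 pair can stay in the six-membered acetonide. The annulation product is then a 2,4-dioxabicyclo[3.3.1]nonan-9-one whose bridgehead C5 and C7 cannot enolize (no β-elimination, no aromatization to the chromone, C5/C7 cis by necessity). On the pyranone ring, C4a and C8 flank C8a just as the enolic OH and the free ortho position sit in kojic acid, so C4a can carry a triflate and C8 an aldehyde.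
4. The pyranone aldehyde comes from kojic acid: Wittig extension of the CH2OH arm with MOM-protected isovanillin, hydrogenation, ortho-hydroxymethylation, O-triflation, oxidation.
5. Ring order: pyranone ring (present in kojic acid) → carbocycle, closed onto the temporary 1,3-dioxane ring in the key step → temporary dioxane ring opened in the last step.

Key step: step 9

## Route

Step 1
Reactants: 1 isovanillin (3-hydroxy-4-methoxybenzaldehyde)
Product: 2 4-methoxy-3-(methoxymethoxy)benzaldehyde
Conditions: MOMCl, iPr2NEt, CH2Cl2, 0 °C → rt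
Reagents that add atoms: chloromethyl methyl ether, COCCl
Why: O-alkylation of the phenol gives a MOM acetal that should survive every basic, reductive and palladium step and fall off in the final acid step.

Step 2
Reactants: 3 kojic acid (5-hydroxy-2-(hydroxymethyl)-4H-pyran-4-one)
Product: 4 chlorokojic acid (2-(chloromethyl)-5-hydroxy-4H-pyran-4-one)
Conditions: SOCl2 (neat), rt
Reagents that add atoms: thionyl chloride, O=S(Cl)Cl
Why: chlorodehydroxylation of the primary allylic-type alcohol with thionyl chloride; the enolic 5-OH does not react.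

Step 3
Reactants: 4 chlorokojic acid
Product: 5 [(5-hydroxy-4-oxo-4H-pyran-2-yl)methyl]triphenylphosphonium chloride
Conditions: PPh3, MeCN, reflux
Reagents that add atoms: triphenylphosphine, c1ccc(cc1)P(c1ccccc1)c1ccccc1
Why: SN2 quaternization of an activated primary chloride.

Step 4
Reactants: 5 phosphonium chloride; 2 4-methoxy-3-(methoxymethoxy)benzaldehyde
Product: 6 (E)-5-hydroxy-2-{2-[4-methoxy-3-(methoxymethoxy)phenyl]ethenyl}-4H-pyran-4-one
Conditions: K2CO3, MeOH/CH2Cl2, rt; aq. NH4Cl work-up
Reagents that add atoms: none
Why: Wittig olefination with the pyranone-stabilized ylide; the alkene geometry is irrelevant because the double bond is hydrogenated next.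

Step 5
Reactants: 6 styryl pyranone
Product: 7 5-hydroxy-2-{2-[4-methoxy-3-(methoxymethoxy)phenyl]ethyl}-4H-pyran-4-one
Conditions: H2 (1 atm), Pd/C (5 %), EtOAc, rt
Reagents that add atoms: none
Why: heterogeneous hydrogenation of the styryl double bond; the aromatic pyranone and the MOM ether should be untouched at 1 atm.

Step 6
Reactants: 7 5-hydroxy-2-(arylethyl)pyranone
Product: 8 3-hydroxy-2-(hydroxymethyl)-6-{2-[4-methoxy-3-(methoxymethoxy)phenyl]ethyl}-4H-pyran-4-one
Conditions: aq. HCHO, NaOH, H2O/MeOH, rt; then HCl to pH 3
Reagents that add atoms: formaldehyde, C=O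
Why: base-mediated hydroxymethylation at the only free position ortho to the enolic hydroxyl (as with kojic acid itself), which puts the future C8 on the future C8a.

Step 7
Reactants: 8 hydroxymethyl enol
Product: 9 2-(hydroxymethyl)-6-{2-[4-methoxy-3-(methoxymethoxy)phenyl]ethyl}-4-oxo-4H-pyran-3-yl trifluoromethanesulfonate
Conditions: PhNTf2, Et3N, CH2Cl2, 0 °C → rt
Reagents that add atoms: N-phenylbis(trifluoromethanesulfonimide), O=S(=O)(N(c1ccccc1)S(=O)(=O)C(F)(F)F)C(F)(F)F
Why: the mild triflating agent sulfonylates only the acidic enolic hydroxyl (future C4a–O) and leaves the primary alcohol free.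

Step 8
Reactants: 9 hydroxymethyl triflate
Product: 10 2-formyl-6-{2-[4-methoxy-3-(methoxymethoxy)phenyl]ethyl}-4-oxo-4H-pyran-3-yl trifluoromethanesulfonate
Conditions: Dess–Martin periodinane, CH2Cl2, 0 °C → rt
Reagents that add atoms: none
Why: Dess–Martin oxidation of the primary alcohol to the non-enolizable aldehyde (future C8) under neutral conditions that leave triflate and MOM ether intact.

Step 9
Reactants: 10 aldehyde triflate; 11 2,2-dimethyl-1,3-dioxan-5-one
Product: 13 (5S,7R,8S)-8-hydroxy-5,7-(isopropylidenedioxy)-2-{2-[4-methoxy-3-(methoxymethoxy)phenyl]ethyl}-6-oxo-5,6,7,8-tetrahydrochromen-4-one (5,7-acetonide-bridged ketone), via anti-aldol adduct 12 (not isolated)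
Conditions: (R)-proline (30 mol %), DMF, 4 °C; then Pd2(dba)3 (5 mol %), Xantphos (12 mol %), KOPh (1.2 equiv) added to the same flask, 4 → 45 °C
Reagents that add atoms: none
Why: Proposed new method: two catalytic cycles that are each known are run as one annulation in one flask on an unprotected aldol. First, (R)-proline turns 11 into its enamine, which adds through the carboxylic-acid-directed chair transition state of proline aldol catalysis to the aldehyde of 10 (C7–C8 bond; closest known type: proline-catalysed anti aldol reactions of 2,2-dimethyl-1,3-dioxan-5-one with aldehydes). Then zerovalent palladium inserts into the C4a–OTf bond and the alkenyl-palladium species is attacked by the C5 enolate (or enamine) carbon of 12, and C–C reductive elimination forms C4a–C5 (closest known types: palladium-catalysed intramolecular α-alkenylation of ketones to bicyclo[3.3.1]nonanones, and amine/palladium cooperative α-arylation of ketones). The six-membered carbocycle closes in this second event by reductive elimination from a seven-membered palladacycle, and because both new bonds start from the α and α′ carbons of one six-membered ketone the product is a 2,4-dioxabicyclo[3.3.1]nonan-9-one fused to the pyranone. C7 (R) and C8 (S) are set by the catalyst (anti aldol, the mirror image of the (S)-proline series), and C5 (S) is set by the ring, since only a cis-diaxial pair of C5 and C7 substituents on the dioxanone can be spanned by the C8–C8a–C4a unit. The step needs the aldol to come before the coupling (secured by running the amine-catalysed addition at 4 °C before the palladium catalyst is added), enolization of 12 toward the unsubstituted C5 and not toward C7 (favoured by the weak phenoxide base), and a product that survives the base (secured by the bridgehead positions of C5 and C7, which forbid enolization and β-elimination of the C8 hydroxyl).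

Step 10
Reactants: 13 bridged ketone
Product: 14 (5S,6S,7S,8S)-6,8-dihydroxy-5,7-(isopropylidenedioxy)-2-{2-[4-methoxy-3-(methoxymethoxy)phenyl]ethyl}-5,6,7,8-tetrahydrochromen-4-one
Conditions: NaBH4, MeOH/CH2Cl2 (1:1), −78 °C
Reagents that add atoms: none
Why: borohydride reduction of the non-enolizable ketone, where hydride is expected to add anti to the two α C–O bonds that both lie on the dioxane face (polar Felkin–Anh control), so the new C6–OH ends cis to O5 and O7, while the vinylogous-ester carbonyl of the pyranone should not be reduced at −78 °C.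

Step 11
Reactants: 14 diol
Product: 16 (5S,6S,7S,8R)-8-chloro-6-hydroxy-5,7-(isopropylidenedioxy)-2-{2-[4-methoxy-3-(methoxymethoxy)phenyl]ethyl}-5,6,7,8-tetrahydrochromen-4-one, via C8 mesylate 15 (not isolated)
Conditions: MsCl, Et3N, CH2Cl2, −40 °C; then LiCl, DMF, 50 °C
Reagents that add atoms: methanesulfonyl chloride, CS(=O)(=O)Cl (its atoms stay only in 15); lithium chloride, [Li+].[Cl-]
Why: the equatorial C8–OH next to the pyranone should be sulfonylated in preference to the C6–OH held between two bridgeheads, and SN2 displacement by chloride with inversion then gives C8–Cl trans to O7; elimination is excluded because C7 is a bridgehead and C8a carries no hydrogen.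

Step 12
Reactants: 16 chloro acetonide
Product: 17 (5S,6S,7S,8R)-8-chloro-5,6,7-trihydroxy-2-[2-(3-hydroxy-4-methoxyphenyl)ethyl]-5,6,7,8-tetrahydro-4H-chromen-4-one (target)
Conditions: TFA/H2O (9:1), 0 °C → rt
Reagents that add atoms: none
Why: acid hydrolysis of the strained bridging ketal and of the aryl MOM acetal in one operation; the trans-chlorohydrin is acid-stable (it would close to the epoxide only under base).

## Compound list

1 | isovanillin (3-hydroxy-4-methoxybenzaldehyde) | COc1ccc(C=O)cc1O | starting material
2 | 4-methoxy-3-(methoxymethoxy)benzaldehyde | COCOc1cc(C=O)ccc1OC | intermediate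
3 | kojic acid (5-hydroxy-2-(hydroxymethyl)-4H-pyran-4-one) | OCc1cc(=O)c(O)co1 | starting material
4 | chlorokojic acid (2-(chloromethyl)-5-hydroxy-4H-pyran-4-one) | ClCc1cc(=O)c(O)co1 | intermediate
5 | [(5-hydroxy-4-oxo-4H-pyran-2-yl)methyl]triphenylphosphonium chloride | O=c1cc(C[P+](c2ccccc2)(c2ccccc2)c2ccccc2)occ1O.[Cl-] | intermediate
6 | (E)-5-hydroxy-2-{2-[4-methoxy-3-(methoxymethoxy)phenyl]ethenyl}-4H-pyran-4-one | COCOc1cc(/C=C/c2cc(=O)c(O)co2)ccc1OC | intermediate
7 | 5-hydroxy-2-{2-[4-methoxy-3-(methoxymethoxy)phenyl]ethyl}-4H-pyran-4-one | COCOc1cc(CCc2cc(=O)c(O)co2)ccc1OC | intermediate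
8 | 3-hydroxy-2-(hydroxymethyl)-6-{2-[4-methoxy-3-(methoxymethoxy)phenyl]ethyl}-4H-pyran-4-one | COCOc1cc(CCc2cc(=O)c(O)c(CO)o2)ccc1OC | intermediate
9 | 2-(hydroxymethyl)-6-{2-[4-methoxy-3-(methoxymethoxy)phenyl]ethyl}-4-oxo-4H-pyran-3-yl trifluoromethanesulfonate | COCOc1cc(CCc2cc(=O)c(OS(=O)(=O)C(F)(F)F)c(CO)o2)ccc1OC | intermediate
10 | 2-formyl-6-{2-[4-methoxy-3-(methoxymethoxy)phenyl]ethyl}-4-oxo-4H-pyran-3-yl trifluoromethanesulfonate | COCOc1cc(CCc2cc(=O)c(OS(=O)(=O)C(F)(F)F)c(C=O)o2)ccc1OC | intermediate
11 | 2,2-dimethyl-1,3-dioxan-5-one | CC1(C)OCC(=O)CO1 | starting material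
12 | anti-aldol adduct: 2-{(S)-hydroxy[(4R)-2,2-dimethyl-5-oxo-1,3-dioxan-4-yl]methyl}-6-{2-[4-methoxy-3-(methoxymethoxy)phenyl]ethyl}-4-oxo-4H-pyran-3-yl trifluoromethanesulfonate (C7 R, C8 S) | CC1(C)OCC(=O)[C@H](O1)[C@H](O)c2oc(CCc3ccc(OC)c(OCOC)c3)cc(=O)c2OS(=O)(=O)C(F)(F)F | intermediate (not isolated)
13 | bridged ketone: (5S,7R,8S)-8-hydroxy-5,7-(isopropylidenedioxy)-2-{2-[4-methoxy-3-(methoxymethoxy)phenyl]ethyl}-7,8-dihydro-4H-chromene-4,6(5H)-dione; O5 and O7 cis and tied by the acetonide, 8-OH cis to O7 | O=c1cc(CCc4ccc(OC)c(OCOC)c4)oc2c1[C@@H]3OC(C)(C)O[C@@H](C3=O)[C@@H]2O | intermediate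
14 | (5S,6S,7S,8S)-6,8-dihydroxy-5,7-(isopropylidenedioxy)-2-{2-[4-methoxy-3-(methoxymethoxy)phenyl]ethyl}-5,6,7,8-tetrahydro-4H-chromen-4-one; O5, O6, O7 and O8 all cis | O=c1cc(CCc4ccc(OC)c(OCOC)c4)oc2c1[C@@H]3OC(C)(C)O[C@@H]([C@H]3O)[C@@H]2O | intermediate
15 | C8 methanesulfonate of 14 | O=c1cc(CCc4ccc(OC)c(OCOC)c4)oc2c1[C@@H]3OC(C)(C)O[C@@H]([C@H]3O)[C@@H]2OS(C)(=O)=O | intermediate (not isolated)
16 | (5S,6S,7S,8R)-8-chloro-6-hydroxy-5,7-(isopropylidenedioxy)-2-{2-[4-methoxy-3-(methoxymethoxy)phenyl]ethyl}-5,6,7,8-tetrahydro-4H-chromen-4-one; Cl trans to O7 | O=c1cc(CCc4ccc(OC)c(OCOC)c4)oc2c1[C@@H]3OC(C)(C)O[C@@H]([C@H]3O)[C@H]2Cl | intermediate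
17 | (5S,6S,7S,8R)-8-chloro-5,6,7-trihydroxy-2-[2-(3-hydroxy-4-methoxyphenyl)ethyl]-5,6,7,8-tetrahydro-4H-chromen-4-one | COc1ccc(CCc2cc(=O)c3c(o2)[C@H](Cl)[C@@H](O)[C@@H](O)[C@H]3O)cc1O | target

## Step count and risks

Total steps: 12. Longest linear sequence: 11 steps (kojic acid 3 → 17, steps 2–12); step 1 is a one-step side branch.

**Step 9 (carries the label).** What may go wrong: retro-aldol cleavage or dehydration of the unprotected aldol adduct once base and heat are applied; intermolecular alkenylation of surplus dioxanone competing with ring closure; erosion of enantiomeric purity through reversible aldolization. Fallback with known chemistry, run stepwise: from 10 and 11 the proline aldol alone (DMF, 4 °C) is worked up to isolate 12. Its C8 hydroxyl is silylated (TBSOTf, 2,6-lutidine, CH2Cl2, −78 °C) to the O8-tert-butyldimethylsilyl ether of the aldol adduct F1, which can no longer undergo retro-aldol cleavage. The established intramolecular palladium-catalysed ketone α-alkenylation (Pd(PPh3)4, KOPh, THF, 65 °C) then closes the carbocycle to the O8-silyl ether of the bridged ketone F2. HF·pyridine in THF removes the silyl group and the sequence rejoins the route at 13.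

**Step 10.** What may go wrong: poor facial selectivity, with hydride entering from the dioxane face (the sterically more open side, possibly helped by cation binding to O5 and O7) and giving the C6 epimer. Fallback: the reduction is moved from kinetic to thermodynamic control by an equilibrating Meerwein–Ponndorf–Verley reduction of 13 (Al(OiPr)3, iPrOH/toluene, 60 °C). Under reversible hydride transfer the aluminium alkoxide that is axial on the dioxane ring and chelated by O5 and O7 should accumulate; it is the alkoxide of 14, where the route is rejoined. No new compound is involved.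

**Step 11.** What may go wrong: incomplete discrimination between the two secondary hydroxyls; slow displacement next to the axial C7–O bond; loss of configuration at C8 by chloride exchange on the product.

## Further compounds

F1 | step 9 | O8-tert-butyldimethylsilyl ether of aldol adduct 12 | CC1(C)OCC(=O)[C@H](O1)[C@H](O[Si](C)(C)C(C)(C)C)c2oc(CCc3ccc(OC)c(OCOC)c3)cc(=O)c2OS(=O)(=O)C(F)(F)F
F2 | step 9 | O8-tert-butyldimethylsilyl ether of bridged ketone 13 | O=c1cc(CCc4ccc(OC)c(OCOC)c4)oc2c1[C@@H]3OC(C)(C)O[C@@H](C3=O)[C@@H]2O[Si](C)(C)C(C)(C)C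
F0 | step 10 | none | none
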